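**Unit first.** I count in one unit, the fraction of the substrate charge. The flask is delta followed further, so I ask where it stops and then how fast it gets there.

| flask | substrate | reagent | scavenger | free catalyst | added ligand | remark | time |
|---|---|---|---|---|---|---|---|
| delta | 20 mM | 19 mM | 16 mM | 0.20 mM | 0.18 mM | the very flask that is asked about, followed so far |  |
| beta | 20 mM | 19 mM | 16 mM | 0.20 mM | 0.090 mM | run made earlier |  |
| flask | 20 mM | 19.0 mM | 16.0 mM | 0.20 mM | 0.18 mM |  | 3.0 min |

delta run (percent of the substrate charged)

| time / s | substrate / % | target / % |
|---|---|---|
| 10.0 | 88 | 12 |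
| 20.0 | 79 | 16 |
| 30.0 | 74 | 28 |
| 40.0 | 69 | 33 |
| 50.0 | 61 | 38 |

beta run (percent of the substrate charged)

| time / min | substrate / % | target / % |
|---|---|---|
| 0.250 | 83 | 17 |
| 0.417 | 75 | 26 |
| 0.833 | 59 | 42 |
| 1.50 | 37 | 62 |
| 3.00 | 16 | 86 |

(standard deviation of a reading: 1.5 percentage points)

- the earlier runs do not show how much of reagent is bound; that part of a forecast is a guess

- part of the substrate that has reacted at 3.0 min
- share of the unused reagent that is free and not bound as idle adduct, at 3.0 min

**Substrate, reagent.** I assume one reagent per substrate, which makes reagent the limiting reagent of this pair. My ceiling 95.0% is the reagent charge over the substrate charge. By hand, more reagent lifts it and more substrate lowers it, as long as reagent stays below substrate. Both runs share this ceiling, so neither tests it.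

**Added ligand.** Delta has twice the ligand of beta. Yet at 50.0 s substrate reads 61% in delta and 59% in beta, a gap of 2 percentage points against a scatter of 1.5 points. I give ligand no term of its own.

**Time.** I treat the approach to the ceiling as a first-order lag. Delta's last reading then gives a time constant of 1.58 min. The asked time is 1.90 of these, so I reckon 80.8% reacted. Scavenger and catalyst are the same in both runs, so I can read nothing about them. The runs show no binding, so I have no reckoning for the free share.

**The forecast.** It gives 80% reacted and 50% free, the latter “essentially a guess near the middle”. I stay with my own figure.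

**The flask.** At 3.0 min the flask has reacted 83.0%, which is 87.4% of the ceiling, and 99.2% of its unused reagent is free, 49 points above the forecast. At 30.0 min it has reacted 95.0%, level with the ceiling.

    catalyst intermediate A → released group + catalyst intermediate B (k = 6.60 s⁻¹)
    target + released group → side product (k = 0.0890 M⁻¹ s⁻¹)
    free catalyst + added ligand ⇌ idle complex (K = 4500 M⁻¹, k = 180 M⁻¹ s⁻¹)
    catalyst intermediate C → free catalyst + target (k = 6.40 s⁻¹)
    scavenger + released group → scavenged by-product (k = 110 M⁻¹ s⁻¹)
    reagent + released group ⇌ idle adduct, settled at all times (K = 12.0 M⁻¹)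
    substrate + catalyst intermediate B ⇌ catalyst intermediate C (K = 80.0 M⁻¹, k = 2400 M⁻¹ s⁻¹)
    reagent + free catalyst ⇌ catalyst intermediate A (K = 18.0 M⁻¹, k = 9700 M⁻¹ s⁻¹)

**Less reagent.** A neighbour flask holds 7.6 mM of reagent, with its other charges and its time as in the flask. Its ceiling is 38.0%, and the same time constant gives 32.3%. At 3.0 min this neighbour flask has reacted 35.2%, with 7.4% of its reagent charge left.

The runs come from a simulation with made-up constants; noise was put on by code.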